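- The product we care about is the target, and what is asked is its share beside the isomer of the product, so we first ask which of the given numbers that share can feel.

| flask | starting material | partner | protic impurity | free catalyst | remark | time |
|---|---|---|---|---|---|---|
| midnight | 1.5 M | 1.8 M | 0.015 M | 38 mM | run made earlier |  |
| dawn | 1.5 M | 1.8 M | 0.060 M | 38 mM | run made earlier |  |
| flask | 1.5 M | 1.80 M | 0.0300 M | 38 mM |  | 12 h |

| run | time / h | target / % | isomer of the product / % |
|---|---|---|---|
| midnight | 1.00 | 36.9 | 0.6 |
| midnight | 2.00 | 45.8 | 1.2 |
| midnight | 3.00 | 48.2 | 1.6 |
| midnight | 6.00 | 46.5 | 2.6 |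
| midnight | 12.0 | 45.7 | 3.8 |
| dawn | 2.50 | 45.7 | 1.9 |
| dawn | 5.00 | 47.1 | 2.6 |
| dawn | 8.00 | 45.9 | 2.4 |
| dawn | 10.0 | 45.6 | 3.1 |
| dawn | 12.0 | 45.3 | 3.0 |

(each reading ± 0.5 percentage points)

1. share of target in target plus isomer of the product at 4.0 min
2. share of target in target plus isomer of the product at 12 h
3. which of target and isomer of the product there is more of at 12 h



- Take the midnight run at 12.0 h. If its isomer reading were off by the scatter of 0.5 percentage points, the share of target would move by 0.92 points. If its target reading were off by as much, the share would move by 0.077 points. The isomer reading moves the share more, so that is the reading we must know well.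
- Next comes the protic impurity. Between 0.015 M in the midnight run and 0.060 M in the dawn run, the share at 12.0 h goes from 92.3% to 93.8%. That shift of 1.5 points stands against 0.92 points of scatter on each share, so we do not read a clear effect of the impurity. The new flask's 0.0300 M also lies between the two charges.
- We therefore average the two runs at 12.0 h and get 7.47%. We call this reading ρ, the amount of isomer of the product over the amount of target, a selectivity in the usual term.
- Our own reckoning for the new flask at 12 h is a share of 1/(1+ρ), which is 93.0%, with target ahead.
- The forecast gives 98.5% at 4.0 min, 93% at 12 h and target in the lead: “Target clearly leads.”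

- The new flask gives 98.3% at 4.0 min and 93.1% at 12 h, with target at 44.9% and isomer of the product at 3.31%.

    starting material + partner ⇌ target (K = 1.60 /M, k = 1.18 × 10⁻⁴ /M/s)
    starting material + partner ⇌ isomer of the product (K = 28.0 /M, k = 1.83 × 10⁻⁶ /M/s)
    target + free catalyst ⇌ isomer of the product + free catalyst, rate k3*[free catalyst]*[target] forward; the back reaction follows from the equilibrium constant (k = 7.09 × 10⁻⁴ /M/s)
    2 free catalyst → spent catalyst (k = 0.129 /M/s)
    partner + protic impurity → quenched reagent (k = 0.0681 /M/s)
    starting material ⇌ dormant form (K = 1.00, k = 5.15 × 10⁻⁵ /s)

- Multiplying the new flask's target by ρ gives 3.35% of isomer. The step from partner and protic impurity to quenched reagent makes no difference to this share at 12 h. The neighbouring flask charged with 0.72 M of partner holds about half as much target at 12.0 h, 21.7%. There ρ gives 1.62% of isomer, the neighbouring flask holds 1.59%, and its share of target is 93.2%.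

All runs are calculated for substances that don't exist; scatter was added.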